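I began from a leftover: the last step runs on whatever coupling partner the first coupling spares.

| setting | zeta | gamma |
|---|---|---|
| substrate | 0.30 M | 0.30 M |
| coupling partner | 1.10 equiv | 2.60 equiv |
| time | 10 min | 10 min |

    coupling partner + target ⇌ idle adduct, settled at all times (K1 = 112 M⁻¹)
    substrate → intermediate A (k2 = 0.00914 s⁻¹)
    coupling partner + intermediate B → intermediate C (k3 = 0.0306 M⁻¹ s⁻¹)
    intermediate A → intermediate B (k4 = 0.00629 s⁻¹)
    intermediate B → side product (k5 = 0.00228 s⁻¹)
    coupling partner + intermediate C → target (k6 = 0.00412 M⁻¹ s⁻¹)

- which of the two there is more of at the end, zeta (side product / target)
- which of the two there is more of at the end, gamma (side product / target)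
- amount of target at the end, in percent of the substrate charged, zeta
- amount of target at the end, in percent of the substrate charged, gamma

My first question was where intermediate B goes, since it can couple or fall to side product. I took the break-even concentration c*, the rate constant of that loss over the rate constant of the coupling, at which both branches run equally: 0.0745 M. The share of intermediate B lost is then c*/(c* + c(coupling partner)), and c(coupling partner)/c* is the selectivity factor of this fork. At the charged 0.330 M in zeta the loss is 18.4%, and at the charged 0.780 M in gamma it is 8.72%.

So how much coupling partner does the capture leave? Before the last step draws on it, zeta keeps 0.0853 M, close to c*, while gamma keeps 0.506 M.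

How much of the captured material then goes on to target? I let intermediate C arrive after the half-lives of substrate and intermediate A, 3.10 min together, and for the rest of the run let it react as a pseudo-first-order step, with the coupling partner held at that leftover. This estimate gave zeta 11.0% target, less than the 18.4% of side product from the fork. It gave gamma 52.8% target, more than its 8.72% of side product. So I put side product ahead in zeta and target ahead in gamma.

The forecast named side product for zeta with 11.5% target, and target for gamma with 37% target, where “the partner stays plentiful”. My target for gamma was higher than the forecast's.

The simulation gave zeta 10.8% target against 22.0% side product, and gamma 35.6% target against 10.4% side product.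

Neither flask had come to rest at 10.0 min. In gamma, 10.7% still stood before the fork or at it, and 0.333 M of coupling partner put the loss at 18.3%, so I reckoned side product would reach 12.4%. It read 12.8% at 100 min, while target rose to 82.1%. In zeta, 19.8% and 0.0935 M gave a loss of 44.3% and side product of 30.7%. It read 33.1% at 100 min, with target at 28.9% and coupling partner down to 1.95% of its charge.

The constants used here are those of an exercise; the result is computed.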